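## The problem

Compound 21, 7-hydroxy-3-[2-hydroxy-4-methoxy-5-(3-methylbut-2-enyl)phenyl]chromen-4-one, is an isoflavone. A benzo-fused γ-pyrone (rings A and C) is joined through the C3–C1' bond to a 1,2,4,5-tetrasubstituted benzene (ring B). There is no stereocentre, so the synthesis has to solve regiochemistry and the timing of functional groups. The only stereochemical element that appears on the way is the geometry of an open-chain enol ether, and it is erased when ring C closes. Of the three aryl oxygens, 4'-O is a methyl ether while 7-O and 2'-O are free phenols, so the three must be distinguished from the outset. The 2'-oxygen is the delicate one: in any open-chain precursor of ring C it can reach C2 and close a furan (a 3-aroylbenzofuran), in competition with the ring-A oxygen that should close the pyranone. The prenyl chain at C5' is a trisubstituted alkene that excludes hydrogenolysis, electrophilic halogen and strong protic acid late in the route, and the γ-pyrone itself opens in hot alkali. The feature that invites a short convergent plan is C4: a lone carbonyl carbon flanked by C4a of ring A and by C3, which already carries ring B and the C2 enol-ether carbon. C4 can therefore be carbon monoxide, inserted between a ring-B vinyl electrophile and a ring-A aryl nucleophile.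

## Retrosynthesis

**21 from 20.** The last cut is the O–Si bond at O2'. Silyl ether 20 is the complete isoflavone with only the 2'-oxygen masked. A bulky triisopropylsilyl group is chosen because it survives organolithium addition, enolate formation, carbonate base at 80 °C and dilute acid, yet falls to buffered fluoride, which touches neither the prenyl alkene nor the pyranone. The forward step only has to be mild.

**20 from 18 (through 19).** The O1–C2 bond is cut, which opens ring C to the β-methoxy enone 18. This compound is already at the chromone oxidation level, so ring closure needs no redox step, only addition of the ring-A oxygen to C2 and loss of the methoxy group. Ring A carries acetal (methoxymethyl) protection, which acid removes while the silyl ether on ring B stays. The free 2-hydroxyaryl ketone 19 therefore forms with the 2'-oxygen still blocked, and only the pyranone can close. Cutting C3–C1' instead (a 3-halochromone and a ring-B boronate) was considered, but it leaves the carbonyl carbon and ring C to be built separately.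

**18 from 11, 16 and 17.** Both bonds to C4 are cut at once: C3–C4 and C4–C4a. This gives vinyl triflate 11 (ring B with C2 and C3), boronic acid 16 (ring A) and carbon monoxide 17 (C4). The precursors are two separately made arenes of similar size, so the route is convergent. The forward reaction must let carbon monoxide insert before the arylboron reagent transmetalates, and it must leave the silyl ether, the acetals and the prenyl alkene untouched. No ring closes here, which keeps the key step free of any competition between the two ortho oxygens.

**11 from 9, 8, 5 and 6.** The C–O bond of the triflate is cut back to α-methoxy ketone 9, which has a single enolisable position, so the regiochemistry of enolisation is not in question (the enolate is 10). Ketone 9 comes from alcohol 8 by oxidation. Alcohol 8 arises by cutting the C3–C2 bond to aldehyde 5 and stannane 6, the source of methoxymethyllithium 7. This one-carbon homologation installs C2 with its methoxy group already in place, so no later formylation of a deoxybenzoin is needed.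

**5 from 4, 2, 3 and 1.** The silyl ether of 5 is removed on paper to phenol 4. The C5'–CH2 bond is then cut to aryl bromide 2 and prenylstannane 3. A stannane is preferred to a prenylboronate or a prenylzinc reagent because those add to a free aldehyde, whereas the tin reagent does not without a Lewis acid. Bromide 2 comes from 2-hydroxy-4-methoxybenzaldehyde 1, in which the hydroxyl (para) and the methoxy group (ortho) both direct bromine to C5 and the position between the two oxygens is hindered. The commercial aldehyde already holds the 2'-OH/4'-OMe differentiation.

**16 from 13 and 12.** The C–B bond is cut to bromide 13 (through aryllithium 14 and borate 15), and the two acetals are cut to 4-bromoresorcinol 12. The bromine of 12 marks the carbon that becomes C4a. Direct metalation of the unbrominated bis-acetal would instead occur between the two oxygens, so the halogen is needed to fix the position.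

## Roads not taken

**Alternative 1:** Ring B is built on a finished chromone by a Danheiser benzannulation. The cut removes four ring-B bonds (C1'–C2', C2'–C3', C4'–C5', C5'–C6'). In the forward step, irradiation of diazo dienone A2 triggers a Wolff rearrangement to a vinylketene. The ketene adds alkynyl ether A3 in a (2+2) sense, the cyclobutenone opens, and a six-electron electrocyclisation followed by tautomerisation gives phenol A1. The merits are real. The positions of all four ring-B substituents follow from connectivity alone, the 2'-OH emerges free and already distinguished from the 4'-methoxy group, and A1 needs only one acetal cleavage to reach 21, against two closing steps in the chosen plan. The weak points lie in A2 and in the photochemistry. The diazo carbon of A2 carries the prenyl CH2, so a 1,2-hydrogen shift of the carbene to a dienone competes with the Wolff migration. The chromone and the cross-conjugated enone are chromophores with photoreactions of their own, and A3 is volatile, unstable and needed in excess. A2 must also be assembled over several steps through a sensitive α-alkyl diazo ketone. On endgame economy and on freedom from orthogonal protection this route is better. The chosen plan sets against it two stable, storable fragments and a bond-forming step from an established reaction class.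

**Alternative 2:** The C2=C3 bond is formed by ring-closing metathesis. Diene A5 carries an O-vinyl ether on ring A and a 1-arylvinyl group, and is closed with the second-generation Grubbs catalyst (H2IMes)(PCy3)Cl2Ru=CHPh to the 4-silyloxy-4H-chromene A4. The merits are neutral conditions, no toxic gas, and the fact that the 2'-oxygen cannot interfere with the ring closure, so one kind of protecting group serves for both phenols. For this target the drawbacks outweigh that. A4 is at the wrong oxidation level: C4 is an sp3 carbon with a stereocentre that must then be destroyed, so desilylation, oxidation and deprotection follow. A4 is also a vinylogous acetal that ionises easily to a benzopyrylium ion. The vinyl ether gives a poorly turning-over alkoxycarbene on ruthenium, the other alkene is 1,1-disubstituted next to an ortho-substituted arene, and the prenyl alkene is a competing metathesis site. A5 in turn needs an O-vinylation and the addition of a 1-arylvinyl metal to a salicylaldehyde. The alternative avoids carbon monoxide and an acid-sensitive enol triflate, and that is a fair point in its favour. The chosen plan delivers the chromone oxidation level directly and has fewer steps after the key event.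

**Alternative 3:** Ring C is closed by a hetero-Diels–Alder reaction of a quinoketene. The cut is C3–C4 together with O1–C2. Photolysis of benzodioxinone A7 expels its ketal carbon and gives a quinoketene, which is to add enol ether A8 in a (4+2) sense. Loss of the C2 methoxy group on acidic work-up then gives isoflavone A6. This is the shortest road. Both partners are two or three steps from commercial material, two bonds and a ring form in one operation, and A6 needs a single global acetal cleavage to reach 21. In step count it is better than the chosen plan. Its weakness is reliability. Quinoketenes generated this way are well known to be captured by heteroatom nucleophiles, but capture by an enol ether in the (4+2) mode is not established to the same degree. A (2+2) addition across the ketene C=C bond, photoisomerisation and photocycloaddition of the electron-rich styrene A8, and reaction at the prenyl alkene are all plausible diversions. The plan would amount to method development at the decisive step. The chosen route forms the same C3–C4 bond and accepts more steps in exchange for a key step of a known type.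

Key step: step 9

Remark on the chemistry: the (Z) geometry written for 10, 11, 18 and 19 is the one expected from a potassium-chelated enolate. It has no bearing on 21, because C2=C3 is re-formed when ring C closes.

## Route

Step 1
Reactants: 1 2-hydroxy-4-methoxybenzaldehyde
Product: 2 5-bromo-2-hydroxy-4-methoxybenzaldehyde
Conditions: Br2, NaOAc, AcOH, rt
Reagents that add atoms: bromine, BrBr
Why: Electrophilic aromatic bromination; C5 is para to the hydroxyl and ortho to the methoxy group, while the position between the two oxygens is hindered, so the 5-bromo isomer should form selectively.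

Step 2
Reactants: 2 5-bromo-2-hydroxy-4-methoxybenzaldehyde; 3 tributyl(3-methylbut-2-enyl)stannane
Product: 4 2-hydroxy-4-methoxy-5-(3-methylbut-2-enyl)benzaldehyde
Conditions: Pd(PPh3)4 (cat.), DMF, 100 °C
Reagents that add atoms: none
Why: Migita–Kosugi–Stille coupling of an aryl bromide with an allylic stannane; the prenyl(aryl)palladium intermediate should eliminate at its less substituted terminus and give the linear prenyl arene. The stannane does not add to the deactivated, hydrogen-bonded aldehyde without a Lewis acid, and the free phenol allows tin residues to be removed by base extraction.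

Step 3
Reactants: 4 2-hydroxy-4-methoxy-5-(3-methylbut-2-enyl)benzaldehyde
Product: 5 4-methoxy-5-(3-methylbut-2-enyl)-2-(triisopropylsilyloxy)benzaldehyde
Conditions: TIPSCl, imidazole, DMF, rt to 40 °C
Reagents that add atoms: chlorotriisopropylsilane, CC(C)[Si](Cl)(C(C)C)C(C)C
Why: Standard O-silylation of a phenol; the bulky silyl group is chosen so that the future 2'-oxygen survives organolithium, enolate, carbonate and dilute-acid conditions and is released only by fluoride.

Step 4
Reactants: 5 4-methoxy-5-(3-methylbut-2-enyl)-2-(triisopropylsilyloxy)benzaldehyde; 6 tributyl(methoxymethyl)stannane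
Product: 8 rac-2-methoxy-1-[4-methoxy-5-(3-methylbut-2-enyl)-2-(triisopropylsilyloxy)phenyl]ethanol, via methoxymethyllithium 7 (not isolated)
Conditions: 6, n-BuLi, THF, −78 °C; then 5, −78 °C; aq NH4Cl at −78 °C
Reagents that add atoms: none
Why: Tin–lithium exchange gives the α-alkoxy organolithium, which adds 1,2 to the aryl aldehyde at low temperature. The carbinol centre forms as a racemate and is removed in step 5, and the cold quench limits silyl transfer from the aryl oxygen to the alkoxide.

Step 5
Reactants: 8 rac-2-methoxy-1-[4-methoxy-5-(3-methylbut-2-enyl)-2-(triisopropylsilyloxy)phenyl]ethanol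
Product: 9 2-methoxy-1-[4-methoxy-5-(3-methylbut-2-enyl)-2-(triisopropylsilyloxy)phenyl]ethanone
Conditions: Dess–Martin periodinane, NaHCO3, CH2Cl2, 0 °C to rt
Reagents that add atoms: none
Why: Dess–Martin oxidation of a secondary benzylic alcohol under buffered, non-acidic conditions, which spares the prenyl alkene and the silyl ether and avoids ionisation of the electron-rich benzylic position.

Step 6
Reactants: 9 2-methoxy-1-[4-methoxy-5-(3-methylbut-2-enyl)-2-(triisopropylsilyloxy)phenyl]ethanone
Product: 11 (Z)-2-methoxy-1-[4-methoxy-5-(3-methylbut-2-enyl)-2-(triisopropylsilyloxy)phenyl]ethenyl trifluoromethanesulfonate, via potassium (Z)-enolate 10 (not isolated)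
Conditions: KN(SiMe3)2, THF, −78 °C; PhNTf2, −78 to 0 °C; chromatography on Et3N-deactivated silica
Reagents that add atoms: N-phenylbis(trifluoromethanesulfonimide), O=S(=O)(N(c1ccccc1)S(=O)(=O)C(F)(F)F)C(F)(F)F
Why: Enol triflate formation; the ketone has one enolisable position, the potassium-chelated (Z)-enolate is expected, and O-sulfonylation by PhNTf2 is standard for potassium enolates. The geometry is immaterial for 21.

Step 7
Reactants: 12 4-bromobenzene-1,3-diol
Product: 13 1-bromo-2,4-bis(methoxymethoxy)benzene
Conditions: MOMCl, iPr2NEt, CH2Cl2, 0 °C to rt
Reagents that add atoms: chloromethyl methyl ether, COCCl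
Why: Double O-alkylation of the phenols to methoxymethyl acetals, which resist organolithium and carbonate base and are cleaved later by dilute acid.

Step 8
Reactants: 13 1-bromo-2,4-bis(methoxymethoxy)benzene
Product: 16 [2,4-bis(methoxymethoxy)phenyl]boronic acid, via aryllithium 14 (not isolated), via lithium triisopropoxyborate 15 (not isolated)
Conditions: n-BuLi, THF, −78 °C; B(OiPr)3, −78 °C to rt; aq NH4Cl
Reagents that add atoms: triisopropyl borate, CC(C)OB(OC(C)C)OC(C)C; water, O
Why: Lithiation–borylation; bromine–lithium exchange is faster than directed ortho-metalation at −78 °C and places boron on the carbon that becomes C4a. The near-neutral hydrolysis keeps the acetals, and the acid should be used fresh because ortho-alkoxy arylboronic acids protodeboronate on standing.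

Step 9
Reactants: 11 (Z)-2-methoxy-1-[4-methoxy-5-(3-methylbut-2-enyl)-2-(triisopropylsilyloxy)phenyl]ethenyl trifluoromethanesulfonate; 16 [2,4-bis(methoxymethoxy)phenyl]boronic acid; 17 carbon monoxide
Product: 18 (Z)-1-[2,4-bis(methoxymethoxy)phenyl]-3-methoxy-2-[4-methoxy-5-(3-methylbut-2-enyl)-2-(triisopropylsilyloxy)phenyl]prop-2-en-1-one
Conditions: Pd(PPh3)4 (5 mol %), K2CO3, CO (3 bar), anisole, 80 °C, 16 (1.5 equiv) added slowly
Reagents that add atoms: none
Why: Zerovalent palladium adds oxidatively to the C–OTf bond of 11 with retention and gives a vinylpalladium triflate that binds CO readily; migratory insertion of the electron-rich vinyl group forms the C3–C4 bond and an acylpalladium species. The carbonate-activated boronate of 16 then transmetalates, and reductive elimination forms the C4–C4a bond, releases ketone 18 and returns zerovalent palladium. The closest known reaction type is the carbonylative Suzuki–Miyaura coupling of alkenyl and aryl triflates with arylboronic acids to give ketones. No ring closes and no stereocentre is formed; the alkene geometry is carried over and is irrelevant later. The selectivity needed is CO insertion before transmetalation, since the reverse order gives the direct vinyl–aryl product. It is favoured by CO pressure, by slow addition of 16, by the slow transmetalation of an ortho-alkoxy boronic acid and by the high migratory aptitude of the donor-substituted vinyl group. Anhydrous carbonate in anisole leaves the silyl ether, the acetals and the prenyl alkene alone, and the excess of 16 covers protodeboronation.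

Step 10
Reactants: 18 (Z)-1-[2,4-bis(methoxymethoxy)phenyl]-3-methoxy-2-[4-methoxy-5-(3-methylbut-2-enyl)-2-(triisopropylsilyloxy)phenyl]prop-2-en-1-one
Product: 20 7-hydroxy-3-[4-methoxy-5-(3-methylbut-2-enyl)-2-(triisopropylsilyloxy)phenyl]chromen-4-one, via dihydroxy enone 19 (not isolated)
Conditions: 3 M HCl (aq), MeOH, 40 °C
Reagents that add atoms: none
Why: Acid-catalysed acetal exchange frees both ring-A phenols; the hydroxyl ortho to the ketone adds to C2 of the β-methoxy enone (6-endo oxa-Michael addition) and methanol is eliminated to give the aromatic γ-pyrone, as in the classical enaminone and enol-ether closures to isoflavones. The aryl silyl ether resists dilute methanolic acid, so the 2'-oxygen cannot close a furan at C2.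

Step 11
Reactants: 20 7-hydroxy-3-[4-methoxy-5-(3-methylbut-2-enyl)-2-(triisopropylsilyloxy)phenyl]chromen-4-one
Product: 21 7-hydroxy-3-[2-hydroxy-4-methoxy-5-(3-methylbut-2-enyl)phenyl]chromen-4-one
Conditions: Bu4NF, AcOH, THF, 0 °C
Reagents that add atoms: none
Why: Fluoride-mediated cleavage of the aryl silyl ether; buffering with acetic acid keeps the medium near neutral so that the pyranone and the liberated 2'-phenol are not exposed to strong base.

## Compound list

1 | 2-hydroxy-4-methoxybenzaldehyde | COc1ccc(C=O)c(O)c1 | starting material
2 | 5-bromo-2-hydroxy-4-methoxybenzaldehyde | COc1cc(O)c(C=O)cc1Br | intermediate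
3 | tributyl(3-methylbut-2-enyl)stannane | CCCC[Sn](CCCC)(CCCC)CC=C(C)C | starting material
4 | 2-hydroxy-4-methoxy-5-(3-methylbut-2-enyl)benzaldehyde | COc1cc(O)c(C=O)cc1CC=C(C)C | intermediate
5 | 4-methoxy-5-(3-methylbut-2-enyl)-2-(triisopropylsilyloxy)benzaldehyde | COc1cc(O[Si](C(C)C)(C(C)C)C(C)C)c(C=O)cc1CC=C(C)C | intermediate
6 | tributyl(methoxymethyl)stannane | CCCC[Sn](CCCC)(CCCC)COC | starting material
7 | methoxymethyllithium | [Li]COC | intermediate
8 | rac-2-methoxy-1-[4-methoxy-5-(3-methylbut-2-enyl)-2-(triisopropylsilyloxy)phenyl]ethanol | COCC(O)c1cc(CC=C(C)C)c(OC)cc1O[Si](C(C)C)(C(C)C)C(C)C | intermediate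
9 | 2-methoxy-1-[4-methoxy-5-(3-methylbut-2-enyl)-2-(triisopropylsilyloxy)phenyl]ethanone | COCC(=O)c1cc(CC=C(C)C)c(OC)cc1O[Si](C(C)C)(C(C)C)C(C)C | intermediate
10 | potassium (Z)-2-methoxy-1-[4-methoxy-5-(3-methylbut-2-enyl)-2-(triisopropylsilyloxy)phenyl]ethenolate | [K+].CO/C=C(\[O-])c1cc(CC=C(C)C)c(OC)cc1O[Si](C(C)C)(C(C)C)C(C)C | intermediate
11 | (Z)-2-methoxy-1-[4-methoxy-5-(3-methylbut-2-enyl)-2-(triisopropylsilyloxy)phenyl]ethenyl trifluoromethanesulfonate | CO/C=C(\OS(=O)(=O)C(F)(F)F)c1cc(CC=C(C)C)c(OC)cc1O[Si](C(C)C)(C(C)C)C(C)C | intermediate
12 | 4-bromobenzene-1,3-diol (4-bromoresorcinol) | Oc1ccc(Br)c(O)c1 | starting material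
13 | 1-bromo-2,4-bis(methoxymethoxy)benzene | COCOc1ccc(Br)c(OCOC)c1 | intermediate
14 | [2,4-bis(methoxymethoxy)phenyl]lithium | [Li]c1ccc(OCOC)cc1OCOC | intermediate
15 | lithium [2,4-bis(methoxymethoxy)phenyl]tri(propan-2-yloxy)borate | [Li+].COCOc1ccc([B-](OC(C)C)(OC(C)C)OC(C)C)c(OCOC)c1 | intermediate
16 | [2,4-bis(methoxymethoxy)phenyl]boronic acid | COCOc1ccc(B(O)O)c(OCOC)c1 | intermediate
17 | carbon monoxide | [C-]#[O+] | starting material
18 | (Z)-1-[2,4-bis(methoxymethoxy)phenyl]-3-methoxy-2-[4-methoxy-5-(3-methylbut-2-enyl)-2-(triisopropylsilyloxy)phenyl]prop-2-en-1-one | COCOc1ccc(C(=O)/C(c2cc(CC=C(C)C)c(OC)cc2O[Si](C(C)C)(C(C)C)C(C)C)=C\OC)c(OCOC)c1 | intermediate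
19 | (Z)-1-(2,4-dihydroxyphenyl)-3-methoxy-2-[4-methoxy-5-(3-methylbut-2-enyl)-2-(triisopropylsilyloxy)phenyl]prop-2-en-1-one | Oc1ccc(C(=O)/C(c2cc(CC=C(C)C)c(OC)cc2O[Si](C(C)C)(C(C)C)C(C)C)=C\OC)c(O)c1 | intermediate
20 | 7-hydroxy-3-[4-methoxy-5-(3-methylbut-2-enyl)-2-(triisopropylsilyloxy)phenyl]chromen-4-one | COc1cc(O[Si](C(C)C)(C(C)C)C(C)C)c(-c2coc3cc(O)ccc3c2=O)cc1CC=C(C)C | intermediate
21 | 7-hydroxy-3-[2-hydroxy-4-methoxy-5-(3-methylbut-2-enyl)phenyl]chromen-4-one | COc1cc(O)c(-c2coc3cc(O)ccc3c2=O)cc1CC=C(C)C | target

## Step count and risks

Total: 11 steps. Longest linear sequence: 9 steps (steps 1–6, then 9, 10 and 11). The ring-A branch is steps 7 and 8.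

**Step 9 (key step).** The most likely failure is transmetalation overtaking CO insertion, which gives the direct vinyl–aryl product. The electron-rich ortho-alkoxy boronic acid may also protodeboronate before it meets the acylpalladium species, and oxidative addition into the hindered, donor-substituted triflate may be slow. The fallback keeps carbon monoxide as C4 but forms the two bonds in separate operations. It sets out from 11 and from 13. Palladium-catalysed aminocarbonylation of 11 (Pd(OAc)2, Xantphos, CO, N,O-dimethylhydroxylamine hydrochloride, Et3N, toluene, 70 °C) has no competing direct coupling and should give the Weinreb amide (Z)-N,3-dimethoxy-N-methyl-2-[4-methoxy-5-(3-methylbut-2-enyl)-2-(triisopropylsilyloxy)phenyl]prop-2-enamide F1. Aryllithium 14, made from 13 as in step 8, is then added to F1 at −78 °C. The chelated tetrahedral adduct collapses on work-up, and the sequence comes back to the route at 18.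

**Step 2.** Allylic transposition in the prenylpalladium intermediate could deliver some of the reverse-prenyl (1,1-dimethylallyl) isomer, and oxidative addition into the electron-rich bromide may be sluggish. The fallback separates C–C bond formation from the question of alkene position. It sets out from 2. Stille coupling with allyltributylstannane, an unsubstituted allyl group for which transposition is degenerate, should give 2-hydroxy-4-methoxy-5-(prop-2-enyl)benzaldehyde F2. Cross-metathesis of F2 with 2-methylbut-2-ene, using the second-generation Grubbs catalyst (H2IMes)(PCy3)Cl2Ru=CHPh in CH2Cl2 at 40 °C, then installs the trisubstituted alkene and returns to the route at 4.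

**Step 4.** The benzylic lithium alkoxide may take the silyl group from the neighbouring aryl oxygen (1,5 oxygen-to-oxygen silyl migration, which would leave a phenoxide). The electron-rich benzylic alcohol can also ionise if the work-up turns acidic. The fallback changes the order of events so that an alkoxide and an aryl silyl ether never coexist. It sets out from 4. The phenol is deprotonated with LiN(SiMe3)2 and the phenoxide is treated with 7 (from 6 and n-BuLi), giving rac-2-(1-hydroxy-2-methoxyethyl)-5-methoxy-4-(3-methylbut-2-enyl)phenol F3. Selective silylation of the more acidic phenolic hydroxyl of F3 (TIPSCl, imidazole, DMF) returns to the route at 8.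

**Step 10.** Protic acid may add to the prenyl alkene in the Markovnikov sense. The silyl ether may also be lost before ring C has closed, which would let the 2'-oxygen close a furan at C2. The fallback removes acid from the endgame by relying on two silyl groups of different lability. It sets out from 12 and from 11. Silylation of 12 (TBSCl, imidazole, DMF) gives 1-bromo-2,4-bis(tert-butyldimethylsilyloxy)benzene F4. Miyaura borylation of F4 (B2pin2, PdCl2(dppf), KOAc, dioxane, 80 °C) avoids an ortho-silyloxy aryllithium and gives 2-[2,4-bis(tert-butyldimethylsilyloxy)phenyl]-4,4,5,5-tetramethyl-1,3,2-dioxaborolane F5. Carbonylative coupling of F5 with 11 and 17 under the conditions of step 9, with K3PO4 as base, gives (Z)-1-[2,4-bis(tert-butyldimethylsilyloxy)phenyl]-3-methoxy-2-[4-methoxy-5-(3-methylbut-2-enyl)-2-(triisopropylsilyloxy)phenyl]prop-2-en-1-one F6. K2CO3 in MeOH at room temperature then cleaves the two less hindered aryl silyl ethers of F6. The ring-A phenoxide closes the pyranone through 19 with loss of methoxide, and the sequence returns to the route at 20, where the bulkier silyl ether is still in place.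

## Further compounds

F1 | step 9 | (Z)-N,3-dimethoxy-N-methyl-2-[4-methoxy-5-(3-methylbut-2-enyl)-2-(triisopropylsilyloxy)phenyl]prop-2-enamide | CO/C=C(\C(=O)N(C)OC)c1cc(CC=C(C)C)c(OC)cc1O[Si](C(C)C)(C(C)C)C(C)C
F2 | step 2 | 2-hydroxy-4-methoxy-5-(prop-2-enyl)benzaldehyde | COc1cc(O)c(C=O)cc1CC=C
F3 | step 4 | rac-2-(1-hydroxy-2-methoxyethyl)-5-methoxy-4-(3-methylbut-2-enyl)phenol | COCC(O)c1cc(CC=C(C)C)c(OC)cc1O
F4 | step 10 | 1-bromo-2,4-bis(tert-butyldimethylsilyloxy)benzene | CC(C)(C)[Si](C)(C)Oc1ccc(Br)c(O[Si](C)(C)C(C)(C)C)c1
F5 | step 10 | 2-[2,4-bis(tert-butyldimethylsilyloxy)phenyl]-4,4,5,5-tetramethyl-1,3,2-dioxaborolane | CC(C)(C)[Si](C)(C)Oc1ccc(B2OC(C)(C)C(C)(C)O2)c(O[Si](C)(C)C(C)(C)C)c1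
F6 | step 10 | (Z)-1-[2,4-bis(tert-butyldimethylsilyloxy)phenyl]-3-methoxy-2-[4-methoxy-5-(3-methylbut-2-enyl)-2-(triisopropylsilyloxy)phenyl]prop-2-en-1-one | CC(C)(C)[Si](C)(C)Oc1ccc(C(=O)/C(c2cc(CC=C(C)C)c(OC)cc2O[Si](C(C)C)(C(C)C)C(C)C)=C\OC)c(O[Si](C)(C)C(C)(C)C)c1
A1 | alternative 1 | 3-[2-hydroxy-4-methoxy-5-(3-methylbut-2-enyl)phenyl]-7-(methoxymethoxy)chromen-4-one | COCOc1ccc2c(c1)occ(-c1cc(CC=C(C)C)c(OC)cc1O)c2=O
A2 | alternative 1 | (E)-4-diazo-1-[7-(methoxymethoxy)-4-oxochromen-3-yl]-7-methylocta-1,6-dien-3-one | COCOc1ccc2c(c1)occ(/C=C/C(=O)C(=[N+]=[N-])CC=C(C)C)c2=O
A3 | alternative 1 | methoxyethyne | COC#C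
A4 | alternative 2 | rac-4-(tert-butyldimethylsilyloxy)-7-(methoxymethoxy)-3-[4-methoxy-2-(methoxymethoxy)-5-(3-methylbut-2-enyl)phenyl]-4H-chromene | COCOc1ccc2c(c1)OC=C(c1cc(CC=C(C)C)c(OC)cc1OCOC)C2O[Si](C)(C)C(C)(C)C
A5 | alternative 2 | rac-tert-butyl{1-[2-(ethenyloxy)-4-(methoxymethoxy)phenyl]-2-[4-methoxy-2-(methoxymethoxy)-5-(3-methylbut-2-enyl)phenyl]prop-2-enoxy}dimethylsilane | C=COc1cc(OCOC)ccc1C(O[Si](C)(C)C(C)(C)C)C(=C)c1cc(CC=C(C)C)c(OC)cc1OCOC
A6 | alternative 3 | 7-(methoxymethoxy)-3-[4-methoxy-2-(methoxymethoxy)-5-(3-methylbut-2-enyl)phenyl]chromen-4-one | COCOc1ccc2c(c1)occ(-c1cc(CC=C(C)C)c(OC)cc1OCOC)c2=O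
A7 | alternative 3 | 7-(methoxymethoxy)-2,2-dimethyl-1,3-benzodioxin-4-one | COCOc1ccc2c(c1)OC(C)(C)OC2=O
A8 | alternative 3 | (E)-1-methoxy-4-(2-methoxyethenyl)-5-(methoxymethoxy)-2-(3-methylbut-2-enyl)benzene | CO/C=C/c1cc(CC=C(C)C)c(OC)cc1OCOC
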